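- Convert percent to millimolar.

| setting | teal | grey | flask |
|---|---|---|---|
| solid substrate | 5 mM | 7.5 mM | 10 mM |
| gas phase | 0.79 mM (held) | 0.79 mM (held) | 0.79 mM (held) |
| remark | run made earlier | run made earlier |  |
| time |  |  | 10 min |

| run | time / min | product / % |
|---|---|---|
| teal | 2.50 | 5.3 |
| teal | 5.00 | 14.7 |
| teal | 8.00 | 24.0 |
| teal | 10.0 | 32.5 |
| grey | 1.33 | 1.1 |
| grey | 4.00 | 5.7 |
| grey | 6.00 | 10.4 |
| grey | 10.0 | 20.7 |

(scatter of a reading: 1 percentage point)

* how much product there is at 10 min, in percent of the solid substrate charged
* concentration of dissolved gas in solution at 10 min, in percent of saturation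

- solid substrate is a solid; its amount is given per volume of the solution
- at the start none of the gas is dissolved
- on the list of suspects stand: gas phase <-> dissolved gas; starting material + dissolved gas <-> product; solid substrate <-> starting material
- at the start none of the solid substrate is in solution

- At 10.0 min, teal reads 32.5% and grey 20.7%, yet as concentrations these are 1.62 mM and 1.55 mM of [product].
- Two amounts therefore matter: the charge, and the mean of those two values, 1.59 mM, the [product] taken as read at 10 min in teal and grey. Read from these two runs, this behaviour is zero order in the charge.
- Their ratio gives the new flask 15.9% of its 10 mM charge.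
- Going round once more, 1.59 mM is less than the smaller charge, so neither teal nor grey had used up its charge at that time, and this reckoning carries the same amount to the larger charge of the new flask.
- The same amount gives a mean withdrawal of 0.159 mM min⁻¹ of dissolved gas. A first-order crossing with time constant τ supplies this steadily when the deficit below saturation is that rate times τ.
- The first grey reading, 1.1% at 1.33 min, stands near the scatter. Taking that time as a generous τ gives an estimate of 73.3% of saturation, and this reckoning expects about that or more.
- The forecast gives 16% and 50%, calling its gas figure “poorly determined”, so on the gas this reckoning differs from it.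
- The flask gives 16.1% and 90.2%.

    gas phase ⇌ dissolved gas, rate k1*(csat - [dissolved gas]) (kL = 0.0370 s⁻¹)
    starting material + dissolved gas ⇌ product (K = 2100 L mol⁻¹, k = 8.60 L mol⁻¹ s⁻¹)
    solid substrate ⇌ starting material, rate k3*(cs3 - [starting material]) while solid is left; crystals form when [starting material] > cs3 (solubility = 5.30 mM, k = 0.00120 s⁻¹)

- In the flask at 4.61 min, dissolved gas is made, net, 0.991 times as fast as it is used, and its half-life by the forward conversion alone is 1.4 min, short against the 10 min of the run. [dissolved gas] stands at 0.707 mM at 5.00 min and 0.712 mM at 10.0 min. A neighbour flask charged with 25 mM of solid substrate also holds 0.712 mM, and 1.59 mM over that charge is 6.36%, where this neighbour gives 6.43%.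

Readings and results stem from a simulated flask for an exercise.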